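**Assumptions (one line each)**
- Both ring halves of the target are the same trans-fused cyclohexene–oxepane with an angular methyl. They differ only at the carbon next to the CMe2–O carbon, which is C=O in one half and CH–OH in the other. I build the CH–OH half first and convert part of it to the ketone half.
- Baker's yeast is assumed to give the (3S)-ketol from dione 1, and the D-fructose-derived Shi ketone is assumed to give the (R)-epoxide.
- In Step 2, equilibration at 0 °C is assumed to give the chelated, more substituted C2 dianion.

**Retrosynthesis**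
1. The central CH2CH2 comes from selective diimide reduction of an (E)-tetraene. The tetraene comes from Stille couplings of two tetrasubstituted enol triflates with (E)-Bu3SnCH=CHSnBu3.
2. Each enol triflate is made regiospecifically from a ring ketone that carries an α-methyl (this sets the tetrasubstituted alkene) and an α′ quaternary carbon.
3. The oxepane is formed by acid-mediated 7-endo opening of a homoprenyl epoxide by the ring OH.
4. The quaternary methyl centre is set by alkylation of the dianion of (S)-3-hydroxy-2-methylcyclohexanone, with the electrophile entering anti to the oxygen. The carbinol carbon comes from a yeast reduction.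
5. Rings are formed in this order: the cyclohexanone (commercial), the oxepane, the cyclohexene C=C (via the enol triflate), then the C–C link between the halves.

**Route**

**Step 1**
Reactants: 1 (2-methylcyclohexane-1,3-dione)
Product: 2 ((3S)-3-hydroxy-2-methylcyclohexan-1-one, C2 epimeric mixture)
Conditions: baker's yeast, sucrose, H2O, 30 °C
Reagents that add atoms: none
Why: Enantioselective ketoreductase reduction of one carbonyl sets the carbinol carbon as S (Prelog-type selectivity). C2 is epimerisable and is deprotonated in Step 2, so its configuration does not matter.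

**Step 2**
Reactants: 2, 3 (5-bromo-2-methylpent-2-ene)
Product: 4 ((2R,3S)-3-hydroxy-2-methyl-2-(4-methylpent-3-en-1-yl)cyclohexan-1-one)
Conditions: LDA (2.2 equiv), THF, –78 → 0 °C; then 3, NaI, HMPA, –20 °C → rt
Reagents that add atoms: none besides reactant 3 (CC(C)=CCCBr)
Why: The first equivalent of LDA forms the Li-alkoxide and the second forms the enolate. Warming to 0 °C equilibrates to the chelated, more substituted C2 dianion, and A(1,2) strain with the 2-Me holds the C3–OLi pseudo-axial. SN2 alkylation (enolate alkylation, NaI-activated) then occurs axially, anti to oxygen. This puts the chain trans to O and Me cis to O, which is the relative configuration of the target (trans ring fusion after Step 4), and it sets the quaternary centre.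

**Step 3**
Reactants: 4
Product: 6 ((2R,3S)-2-[2-((R)-3,3-dimethyloxiran-2-yl)ethyl]-3-hydroxy-2-methylcyclohexan-1-one)
Conditions: D-fructose-derived Shi ketone (30 mol%), Oxone (5), K2CO3, Bu4NHSO4, Na2B4O7/EDTA, MeCN/DMM, 0 °C
Reagents that add atoms: Oxone, 5 (KHSO5, OOS(=O)(=O)[O-].[K+]), which supplies the epoxide O
Why: Shi asymmetric epoxidation (chiral dioxirane) is catalyst-controlled and selective for the only alkene, the trisubstituted one. It sets the future CH–OH carbon as R. The ketone and alcohol are untouched.

**Step 4**
Reactants: 6
Product: 7 (trans-fused cyclohexanone–oxepane ketol)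
Conditions: CSA (10 mol%), CH2Cl2, 0 °C
Reagents that add atoms: none
Why: Acid-catalysed intramolecular epoxide opening (7-endo) puts the ring OH onto the tertiary epoxide carbon. Inversion there is invisible because of the gem-dimethyl. The C–O bond at the secondary epoxide carbon is not broken, so its R configuration is retained as the CH–OH. The ring O and the chain are trans on the cyclohexane, which gives the trans-fused 6-7 system.

**Step 5**
Reactants: 7, 8 (TBSOTf)
Product: 9 (CH–OTBS ketone)
Conditions: TBSOTf, 2,6-lutidine, CH2Cl2, –78 °C
Reagents that add atoms: TBSOTf, 8 (C[Si](C)(C(C)(C)C)OS(=O)(=O)C(F)(F)F)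
Why: Silylation protects the secondary OH for the enolate chemistry that follows. No stereocentre is touched.

**Step 6**
Reactants: 9, 10 (MeI)
Product: 11 (α-methyl ketone, epimeric at the new CHMe)
Conditions: LDA, THF, –78 °C; then MeI, –78 → 0 °C
Reagents that add atoms: MeI, 10 (CI)
Why: The ketone has a quaternary α-carbon on one side, so only the α′-CH2 can enolise. Enolate C-methylation goes there regiospecifically. The new stereocentre is destroyed in the next step.

**Step 7**
Reactants: 11, 12 (PhNTf2)
Product: 13 (tetrasubstituted enol triflate, OTBS)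
Conditions: KHMDS, THF, –78 °C; then PhNTf2
Reagents that add atoms: PhNTf2, 12 (O=S(=O)(C(F)(F)F)N(c1ccccc1)S(=O)(=O)C(F)(F)F)
Why: Enolisation toward the only enolisable side, followed by O-triflation, places the C=C exactly where the target has it (the ring alkene bearing the methyl).

**Step 8**
Reactants: 13, 14 ((E)-1,2-bis(tributylstannyl)ethene)
Product: 15 (alkenylstannane of the OTBS half)
Conditions: Pd(PPh3)4 (5 mol%), CuCl, LiCl, DMSO/THF, 60 °C; 3 equiv of 14
Reagents that add atoms: 14 is the reactant (CCCC[Sn](CCCC)(CCCC)/C=C/[Sn](CCCC)(CCCC)CCCC)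
Why: Stille coupling (CuCl/LiCl-accelerated) of a hindered cyclohexenyl triflate with a vinylstannane has precedent. A large excess of distannane prevents double coupling, and the (E) geometry is retained.

**Step 9** (parallel branch from 13)
Reactants: 13
Product: 16 (enol triflate with free CH–OH)
Conditions: HF·pyridine, THF/pyridine, 0 °C → rt
Reagents that add atoms: none
Why: Mild, non-nucleophilic desilylation leaves the enol triflate intact (TBAF could cleave it).

**Step 10**
Reactants: 16
Product: 17 (enol triflate with ring ketone, the "ketone half")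
Conditions: Dess–Martin periodinane, NaHCO3, CH2Cl2, rt
Reagents that add atoms: none
Why: Oxidation of the secondary alcohol to the ketone next to the CMe2–O carbon. The other neighbouring carbons are CH2 and quaternary, and the ring-fusion centres are not α to the new C=O, so nothing epimerises.

**Step 11**
Reactants: 15, 17
Product: 18 ((E)-tetraene, OTBS)
Conditions: Pd(PPh3)4, CuCl, LiCl, DMSO, 60 °C
Reagents that add atoms: none
Why: Stille coupling joins the two halves through the vinyl bridge, with the stannane on one half and the triflate on the other, so no statistical mixture forms. The ketone and silyl ether are compatible.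

**Step 12**
Reactants: 18
Product: 19 (TBS-protected target)
Conditions: o-NO2C6H4SO2NHNH2 (NBSH), Et3N, CH2Cl2, –15 °C → rt
Reagents that add atoms: none (only H2 is transferred, as diimide)
Why: Diimide reduces the unhindered trans-disubstituted C=C by syn delivery of H2. The two tetrasubstituted alkenes and the ethers are inert. The ketone is α-quaternary and hindered, so sulfonylhydrazone formation is slow under these non-acidic conditions.

**Step 13**
Reactants: 19
Product: 20 (target)
Conditions: HF·pyridine, THF/pyridine, rt
Reagents that add atoms: none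
Why: Desilylation releases the secondary alcohol. All stereocentres were set earlier and are not touched.

**Compound list**

1 | 2-methylcyclohexane-1,3-dione | CC1C(=O)CCCC1=O | starting material
2 | (3S)-3-hydroxy-2-methylcyclohexan-1-one (C2 epimers) | O[C@H]1CCCC(=O)C1C | intermediate
3 | 5-bromo-2-methylpent-2-ene | CC(C)=CCCBr | starting material
4 | (2R,3S)-3-hydroxy-2-methyl-2-(4-methylpent-3-enyl)cyclohexan-1-one | O[C@H]1CCCC(=O)[C@]1(C)CCC=C(C)C | intermediate
5 | Oxone (KHSO5) | OOS(=O)(=O)[O-].[K+] | reagent
6 | epoxy ketol, (R)-epoxide | O[C@H]1CCCC(=O)[C@]1(C)CC[C@H]1OC1(C)C | intermediate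
7 | trans-fused oxepane–cyclohexanone, CH–OH (R) | O=C1CCC[C@@H]2OC(C)(C)[C@H](O)CC[C@@]12C | intermediate
8 | TBSOTf | C[Si](C)(C(C)(C)C)OS(=O)(=O)C(F)(F)F | reagent
9 | 7 as its TBS ether | O=C1CCC[C@@H]2OC(C)(C)[C@H](O[Si](C)(C)C(C)(C)C)CC[C@@]12C | intermediate
10 | iodomethane | CI | reagent
11 | α-methyl ketone (CHMe epimers) | O=C1C(C)CC[C@@H]2OC(C)(C)[C@H](O[Si](C)(C)C(C)(C)C)CC[C@@]12C | intermediate
12 | PhNTf2 | O=S(=O)(C(F)(F)F)N(c1ccccc1)S(=O)(=O)C(F)(F)F | reagent
13 | enol triflate, OTBS | CC1=C(OS(=O)(=O)C(F)(F)F)[C@]2(C)CC[C@@H](O[Si](C)(C)C(C)(C)C)C(C)(C)O[C@H]2CC1 | intermediate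
14 | (E)-1,2-bis(tributylstannyl)ethene | CCCC[Sn](CCCC)(CCCC)/C=C/[Sn](CCCC)(CCCC)CCCC | starting material (reagent)
15 | vinylstannane of the OTBS half | CC1=C(/C=C/[Sn](CCCC)(CCCC)CCCC)[C@]2(C)CC[C@@H](O[Si](C)(C)C(C)(C)C)C(C)(C)O[C@H]2CC1 | intermediate
16 | enol triflate, CH–OH | CC1=C(OS(=O)(=O)C(F)(F)F)[C@]2(C)CC[C@@H](O)C(C)(C)O[C@H]2CC1 | intermediate
17 | enol triflate, ring ketone | CC1=C(OS(=O)(=O)C(F)(F)F)[C@]2(C)CCC(=O)C(C)(C)O[C@H]2CC1 | intermediate
18 | (E)-tetraene, OTBS | CC1=C(/C=C/C2=C(C)CC[C@@H]3OC(C)(C)[C@H](O[Si](C)(C)C(C)(C)C)CC[C@@]23C)[C@]2(C)CCC(=O)C(C)(C)O[C@H]2CC1 | intermediate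
19 | TBS-protected target | CC1=C(CCC2=C(C)CC[C@@H]3OC(C)(C)[C@H](O[Si](C)(C)C(C)(C)C)CC[C@@]23C)[C@]2(C)CCC(=O)C(C)(C)O[C@H]2CC1 | intermediate
20 | target | CC1=C(CCC2=C(C)CC[C@@H]3OC(C)(C)[C@H](O)CC[C@@]23C)[C@]2(C)CCC(=O)C(C)(C)O[C@H]2CC1 | target

**Totals**
- Total steps: 13 (Steps 9 and 10 form a parallel branch from 13).
- Longest linear sequence: 12 steps, namely 1 → 2 → 3 → 4 → 5 → 6 → 7 → 9 → 10 → 11 → 12 → 13. The route through Step 8 is 11 steps.

**Three steps most likely to fail**
1. **Step 4 (7-endo epoxide opening).** The 6-exo tetrahydropyran (attack at the secondary carbon) may compete or dominate. Fallback: form the C–O bond by Markovnikov hydroalkoxylation instead of epoxide opening.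
   - Alkylate with 2-(2-bromoethyl)-1,3-dioxolane, unmask the aldehyde, and add isopropenylMgBr.
   - Close the ring with Co(salen)/silane/N-fluoropyridinium on the isopropenyl carbinol, fixing the carbinol stereochemistry by oxidation and CBS reduction.
2. **Step 2 (dianion alkylation).** Regiochemistry (C2 vs C6), yield with an unactivated bromide, and the anti selectivity are all uncertain.
3. **Step 11 (Stille coupling of two hindered tetrasubstituted partners).** Fallback: replace the vinyl bridge with an aldehyde-based link.
   - Carbonylate triflates 13 and 17 to the enoates (Pd, CO, MeOH), reduce to the allylic alcohols and then to the aldehydes.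
   - Join them by Julia–Kocienski olefination (sulfone from one half) or McMurry coupling, then hydrogenate the central alkene.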